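**Strategy.** In plakortolide numbering (C1 lactone carbonyl, C2 methylene, C3 peroxy-bearing methine, C4 and C6 quaternary carbons) the γ-lactone ring O–C1–C2–C3–C4 is read as the Baeyer–Villiger product of a cyclobutanone, because C4, the ring carbon next to the ring oxygen, is fully substituted. The key step is a ketene–enol ether [2+2] cycloaddition: methyl(2-bromoallyl)ketene, generated from its acid chloride, and a chiral vinyl ether join C1–C2 and C3–C4 in one operation and create the C4 centre. Oxygen insertion and loss of the auxiliary give an (R)-butenolide. Negishi coupling adds the C7–C14 chain, and hydroperoxysilylation at C6 followed by oxa-Michael addition to C3 closes the 1,2-dioxane.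

Key step: step 3

Remark 1: C7–C14 is the side chain (C8 the methyl-bearing CH, C12=C13 the alkene, C14 the benzylic CH2).
Remark 2 (assumption): the facial sense in step 3 is taken from the s-trans enol ether conformer with the carbinol C–H in the plane of the vinyl group; if the opposite sense were found, the (S)-alcohol would replace 4.
Remark 3: step 13 is not expected to discriminate the two faces of C6. The (6R) epimer is taken on and its epimer is removed by chromatography after step 14. Step 13 is an addition and has no by-product.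

Step 1
Reactants: 1 propanoic acid; 2 2,3-dibromoprop-1-ene
Product: 3 (±)-4-bromo-2-methylpent-4-enoic acid
Conditions: LDA (2.2 equiv), THF/DMPU, 0 °C; then 2, −78 °C → rt; aq. HCl
Reagents that add atoms: none
Why: Alkylation of the carboxylic acid dianion: the α-carbanion displaces the allylic bromide of 2 (SN2, vinylic bromide inert); the α-centre is left racemic because it becomes the sp2 ketene carbon in step 3.

Step 2
Reactants: 4 (R)-1-(2,4,6-triisopropylphenyl)ethanol; 5 butyl vinyl ether
Product: 6 (R)-1-(2,4,6-triisopropylphenyl)ethyl vinyl ether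
Conditions: Pd(OCOCF3)2 (cat.), 4,7-diphenyl-1,10-phenanthroline (cat.), Et3N (cat.), 5 as solvent, 75 °C
Reagents that add atoms: none
Why: Pd(II)-catalysed transfer vinylation (vinyl ether exchange) forms the O–vinyl bond without breaking the carbinol C–O bond, so the (R) centre is retained.

Step 3
Reactants: 3 (±)-4-bromo-2-methylpent-4-enoic acid; 6 (R)-1-(2,4,6-triisopropylphenyl)ethyl vinyl ether
Product: 9 (2R,3R)-2-(2-bromoprop-2-en-1-yl)-2-methyl-3-[(1R)-1-(2,4,6-triisopropylphenyl)ethoxy]cyclobutan-1-one, via acid chloride 7 (not isolated), via ketene 8 (not isolated)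
Conditions: (COCl)2, DMF (cat.), CH2Cl2, 0 °C → rt, evaporate; then slow addition to 6 (excess), Et3N, toluene, 80 °C
Reagents that add atoms: none
Why: Et3N dehydrochlorinates acid chloride 7 to methyl(2-bromoallyl)ketene 8, which adds to enol ether 6 in a thermal Staudinger-type ketene–alkene [2+2] cycloaddition, the closest precedent being the cycloaddition of dialkylketenes with alkyl vinyl ethers. The cyclobutanone closes in a concerted, asynchronous [π2s+π2a] mode in which the nucleophilic CH2 terminus of the enol ether bonds to the ketene carbonyl carbon (C1–C2) and the oxygen-bearing carbon bonds to the ketene α-carbon (C3–C4), so the head-to-tail regiochemistry is fixed by polarity. C3 is set by the auxiliary: in the s-trans enol ether the aryl ring blocks one face and the ketene should add from the methyl side (Si face of the O-bearing carbon). C4 is set in the same event by the orthogonal approach, which places the larger 2-bromoallyl group of the ketene cis to the alkoxy group and the methyl group trans. The step needs cycloaddition to outrun ketene dimerisation (slow addition of 7, excess 6) and needs facial and cis selectivity; the minor diastereomers of 9 are removed by chromatography, which secures the C4 configuration.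

Step 4
Reactants: 9 (2R,3R)-cyclobutanone
Product: 10 (4R,5R)-5-(2-bromoprop-2-en-1-yl)-5-methyl-4-[(1R)-1-(2,4,6-triisopropylphenyl)ethoxy]oxolan-2-one
Conditions: mCPBA, NaHCO3, CH2Cl2, 0 °C → rt
Reagents that add atoms: mCPBA (3-chloroperoxybenzoic acid), OOC(=O)c1cccc(Cl)c1
Why: Baeyer–Villiger oxidation of the strained cyclobutanone: the fully substituted C4 migrates in preference to the CH2 group and with retention, turning the C4–C1 bond into the C4–O–C1 lactone linkage; the electron-poor vinyl bromide is not epoxidised.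

Step 5
Reactants: 10 (4R,5R)-alkoxy lactone
Product: 11 (5R)-5-(2-bromoprop-2-en-1-yl)-5-methylfuran-2(5H)-one
Conditions: LiHMDS, THF, −78 → 0 °C; aq. NH4Cl
Reagents that add atoms: none
Why: E1cB elimination: the lactone enolate at C2 expels the β-alkoxide at C3 to give the butenolide; C4 bears no hydrogen and keeps its configuration, and alcohol 4 is recovered.

Step 6
Reactants: 12 but-3-yn-1-ol; 13 benzyl chloride
Product: 15 (E)-3-methyl-5-phenylpent-3-en-1-ol, via alkenylalane 14 (not isolated)
Conditions: Me3Al (3 equiv), Cp2ZrCl2 (cat.), ClCH2CH2Cl, rt; then 13, Pd(PPh3)4 (cat.), THF, rt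
Reagents that add atoms: trimethylaluminium, C[Al](C)C
Why: Zr-catalysed carboalumination (Negishi) adds methyl and aluminium syn across the alkyne with methyl on the internal carbon, and the Pd-catalysed coupling of alkenylalane 14 with benzyl chloride proceeds with retention, so the C12=C13 alkene is E.

Step 7
Reactants: 15 (E)-3-methyl-5-phenylpent-3-en-1-ol
Product: 16 (E)-3-methyl-5-phenylpent-3-en-1-yl 4-methylbenzenesulfonate
Conditions: TsCl, Et3N, DMAP (cat.), CH2Cl2, 0 °C
Reagents that add atoms: p-toluenesulfonyl chloride, Cc1ccc(cc1)S(=O)(=O)Cl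
Why: Sulfonylation of the primary alcohol gives the leaving group for the sp3–sp3 coupling; no stereocentre is involved.

Step 8
Reactants: 17 (R)-3-bromo-2-methylpropan-1-ol
Product: 18 (R)-(3-bromo-2-methylpropoxy)(tert-butyl)dimethylsilane
Conditions: TBSCl, imidazole, DMF, rt
Reagents that add atoms: tert-butyldimethylsilyl chloride, CC(C)(C)[Si](C)(C)Cl
Why: Silylation of the primary alcohol; the bought stereocentre (the future C8) is not touched.

Step 9
Reactants: 18 (R)-bromide silyl ether; 16 homoallylic tosylate
Product: 20 tert-butyl{[(2S,6E)-2,6-dimethyl-8-phenyloct-6-en-1-yl]oxy}dimethylsilane, via Grignard reagent 19 (not isolated)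
Conditions: Mg, THF, 40 °C; then 16, Li2CuCl4 (cat.), THF, −20 °C → rt
Reagents that add atoms: none
Why: Copper-catalysed Grignard cross-coupling with the primary tosylate forms C9–C10 by SN2; the stereocentre is β to the metal and is retained (the descriptor changes from R to S only through the priority rules).

Step 10
Reactants: 20 silyl ether
Product: 21 (2S,6E)-2,6-dimethyl-8-phenyloct-6-en-1-ol
Conditions: TBAF, THF, rt
Reagents that add atoms: none
Why: Fluoride-mediated desilylation of the primary silyl ether; no stereocentre is affected.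

Step 11
Reactants: 21 (2S,6E)-alcohol
Product: 22 [(2E,7S)-8-iodo-3,7-dimethyloct-2-en-1-yl]benzene
Conditions: I2, PPh3, imidazole, CH2Cl2, 0 °C → rt
Reagents that add atoms: iodine, II
Why: Appel-type iodination by SN2 at the primary CH2; C8 is unaffected.

Step 12
Reactants: 22 (7S)-iodide; 11 (5R)-butenolide
Product: 24 (5R)-5-[(4S,8E)-4,8-dimethyl-2-methylidene-10-phenyldec-8-en-1-yl]-5-methylfuran-2(5H)-one, via organozinc iodide 23 (not isolated)
Conditions: Zn (activated), LiCl, THF, 40 °C; then 11, Pd(dppf)Cl2 (cat.), THF, 50 °C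
Reagents that add atoms: none
Why: Negishi sp3–sp2 coupling: zinc insertion into the primary iodide and Pd-catalysed coupling with the vinylic bromide form C6–C7; alkylzinc halides should not add to the butenolide, and no stereocentre is affected.

Step 13
Reactants: 24 (5R)-butenolide triene
Product: 25 (5R)-5-methyl-5-[(4S,8E)-2,4,8-trimethyl-10-phenyl-2-(triethylsilylperoxy)dec-8-en-1-yl]furan-2(5H)-one (both C6 epimers)
Conditions: Co(thd)2 (cat.), O2 (1 atm), Et3SiH, ClCH2CH2Cl, rt
Reagents that add atoms: dioxygen, O=O; triethylsilane, CC[SiH](CC)CC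
Why: Mukaiyama–Isayama hydroperoxysilylation: Co–H hydrogen-atom transfer to the unhindered 1,1-disubstituted alkene gives the tertiary C6 radical (Markovnikov), which is trapped by O2 and silylated; the trisubstituted and conjugated alkenes should react more slowly, and C6 forms without facial control.

Step 14
Reactants: 25 silyl peroxide (both C6 epimers)
Product: 27 plakortolide G, via hydroperoxide 26 (not isolated)
Conditions: HCl (cat.), MeOH, 0 °C; then Et2NH, CF3CH2OH, rt; chromatography
Reagents that add atoms: none
Why: Acid methanolysis frees the tertiary hydroperoxide, and amine-mediated 6-exo-trig oxa-Michael addition to C3 closes the 1,2-dioxane; the tether through C5 delivers oxygen to the face of C3 syn to C5, so the ring fusion is cis and C3 is set by C4, and the (6S) epimer carried from step 13 is separated here.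

**Compound list**

1 | propanoic acid | CCC(=O)O | starting material
2 | 2,3-dibromoprop-1-ene | C=C(Br)CBr | starting material
3 | (±)-4-bromo-2-methylpent-4-enoic acid | C=C(Br)CC(C)C(=O)O | intermediate
4 | (R)-1-(2,4,6-triisopropylphenyl)ethanol | C[C@@H](O)c1c(C(C)C)cc(C(C)C)cc1C(C)C | starting material
5 | butyl vinyl ether | C=COCCCC | starting material
6 | (R)-1-(2,4,6-triisopropylphenyl)ethyl vinyl ether | C=CO[C@H](C)c1c(C(C)C)cc(C(C)C)cc1C(C)C | intermediate
7 | 4-bromo-2-methylpent-4-enoyl chloride | C=C(Br)CC(C)C(=O)Cl | intermediate (not isolated)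
8 | 4-bromo-2-methylpenta-1,4-dien-1-one, methyl(2-bromoallyl)ketene | C=C(Br)CC(C)=C=O | intermediate (not isolated)
9 | (2R,3R)-2-(2-bromoprop-2-en-1-yl)-2-methyl-3-[(1R)-1-(2,4,6-triisopropylphenyl)ethoxy]cyclobutan-1-one | C=C(Br)C[C@@]1(C)C(=O)C[C@H]1O[C@H](C)c2c(C(C)C)cc(C(C)C)cc2C(C)C | intermediate
10 | (4R,5R)-5-(2-bromoprop-2-en-1-yl)-5-methyl-4-[(1R)-1-(2,4,6-triisopropylphenyl)ethoxy]oxolan-2-one | C=C(Br)C[C@@]1(C)OC(=O)C[C@H]1O[C@H](C)c2c(C(C)C)cc(C(C)C)cc2C(C)C | intermediate
11 | (5R)-5-(2-bromoprop-2-en-1-yl)-5-methylfuran-2(5H)-one | C=C(Br)C[C@@]1(C)OC(=O)C=C1 | intermediate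
12 | but-3-yn-1-ol | C#CCCO | starting material
13 | benzyl chloride | ClCc1ccccc1 | starting material
14 | (E)-1-(dimethylalumanyl)-2-methyl-4-[(dimethylalumanyl)oxy]but-1-ene | C[Al](C)/C=C(\C)CCO[Al](C)C | intermediate (not isolated)
15 | (E)-3-methyl-5-phenylpent-3-en-1-ol | OCC/C(C)=C/Cc1ccccc1 | intermediate
16 | (E)-3-methyl-5-phenylpent-3-en-1-yl 4-methylbenzenesulfonate | Cc1ccc(cc1)S(=O)(=O)OCC/C(C)=C/Cc1ccccc1 | intermediate
17 | (R)-3-bromo-2-methylpropan-1-ol | BrC[C@H](C)CO | starting material
18 | (R)-(3-bromo-2-methylpropoxy)(tert-butyl)dimethylsilane | BrC[C@H](C)CO[Si](C)(C)C(C)(C)C | intermediate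
19 | (R)-{3-[(tert-butyldimethylsilyl)oxy]-2-methylpropyl}magnesium bromide | Br[Mg]C[C@H](C)CO[Si](C)(C)C(C)(C)C | intermediate (not isolated)
20 | tert-butyl{[(2S,6E)-2,6-dimethyl-8-phenyloct-6-en-1-yl]oxy}dimethylsilane | CC(C)(C)[Si](C)(C)OC[C@@H](C)CCC/C(C)=C/Cc1ccccc1 | intermediate
21 | (2S,6E)-2,6-dimethyl-8-phenyloct-6-en-1-ol | OC[C@@H](C)CCC/C(C)=C/Cc1ccccc1 | intermediate
22 | [(2E,7S)-8-iodo-3,7-dimethyloct-2-en-1-yl]benzene | IC[C@@H](C)CCC/C(C)=C/Cc1ccccc1 | intermediate
23 | [(2S,6E)-2,6-dimethyl-8-phenyloct-6-en-1-yl]zinc iodide | I[Zn]C[C@@H](C)CCC/C(C)=C/Cc1ccccc1 | intermediate (not isolated)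
24 | (5R)-5-[(4S,8E)-4,8-dimethyl-2-methylidene-10-phenyldec-8-en-1-yl]-5-methylfuran-2(5H)-one | C=C(C[C@@]1(C)OC(=O)C=C1)C[C@@H](C)CCC/C(C)=C/Cc1ccccc1 | intermediate
25 | (5R)-5-methyl-5-[(4S,8E)-2,4,8-trimethyl-10-phenyl-2-(triethylsilylperoxy)dec-8-en-1-yl]furan-2(5H)-one, both epimers at the peroxy-bearing carbon (C6) | CC[Si](CC)(CC)OOC(C)(C[C@@]1(C)OC(=O)C=C1)C[C@@H](C)CCC/C(C)=C/Cc1ccccc1 | intermediate
26 | (5R)-5-[(4S,8E)-2-hydroperoxy-2,4,8-trimethyl-10-phenyldec-8-en-1-yl]-5-methylfuran-2(5H)-one, both epimers at C6 | OOC(C)(C[C@@]1(C)OC(=O)C=C1)C[C@@H](C)CCC/C(C)=C/Cc1ccccc1 | intermediate (not isolated)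
27 | plakortolide G, (3R,4R,6R)-configured cis-fused peroxylactone with the (8S,12E) side chain | C/C(=C\Cc1ccccc1)CCC[C@H](C)C[C@]1(C)C[C@@]2(C)OC(=O)C[C@H]2OO1 | target

**Total step count:** 14
**Longest linear sequence:** 8 steps (steps 6, 7, 9, 10, 11, 12, 13, 14, from but-3-yn-1-ol)

**Steps most likely to fail**

Step 3. The hindered dialkylketene may react sluggishly with the bulky enol ether and dimerise instead. The methyl and 2-bromoallyl groups may be discriminated poorly (weak cis control at C4), or the auxiliary may give weak facial control. The fallback makes the butenolide by self-regeneration of a stereocentre and sets out from 2. Commercial (2S,5S)-2-tert-butyl-5-methyl-1,3-dioxolan-4-one (the pivalaldehyde acetal of (S)-lactic acid) is deprotonated (LDA, THF, −78 °C) and alkylated with 2 anti to the tert-butyl group, which should give (2S,5R)-5-(2-bromoprop-2-en-1-yl)-2-tert-butyl-5-methyl-1,3-dioxolan-4-one F1. DIBAL-H (−78 °C) reduces the carbonyl group to the lactol (2S,5R)-5-(2-bromoprop-2-en-1-yl)-2-tert-butyl-5-methyl-1,3-dioxolan-4-ol F2. Still–Gennari olefination of F2 (methyl bis(2,2,2-trifluoroethyl)phosphonoacetate, KHMDS, 18-crown-6), in which the lactol opens and loses pivalaldehyde, should give methyl (2Z,4R)-6-bromo-4-hydroxy-4-methylhepta-2,6-dienoate F3. F3 lactonises (TsOH cat.) to butenolide 11, where the fallback comes back to the route.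

Step 13. Hydrogen-atom transfer may also occur at the trisubstituted C12=C13 alkene or at the butenolide, and the radical trapping has no facial bias at C6, so part of the material ends as the 6-epimer. The fallback replaces the radical process by an ionic one and sets out from 24. Peroxymercuration (Hg(OAc)2, anhydrous H2O2, Et2O/CH2Cl2, 0 °C) is a Markovnikov addition that is much faster at a terminal 1,1-disubstituted alkene than at a trisubstituted or conjugated one. It should give (5R)-5-[(4S,8E)-2-[(acetoxymercurio)methyl]-2-hydroperoxy-4,8-dimethyl-10-phenyldec-8-en-1-yl]-5-methylfuran-2(5H)-one F4. Demercuration with alkaline NaBH4 (0 °C) gives hydroperoxide 26, where the fallback comes back to the route (second stage of step 14). This cures the chemoselectivity only; the C6 epimers are still separated after cyclisation.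

Step 12. The butenolide may consume the organozinc reagent or the catalyst (conjugate addition, or Pd-mediated ionisation of the allylic lactone C–O bond), and the alkyl–Pd intermediate may undergo β-hydride elimination. The fallback couples before the enoate is unveiled and sets out from 10. Organozinc iodide 23 is coupled under the same Pd catalysis with lactone 10, in which the enoate is still masked as its β-alkoxy precursor. This should give (4R,5R)-5-[(4S,8E)-4,8-dimethyl-2-methylidene-10-phenyldec-8-en-1-yl]-5-methyl-4-[(1R)-1-(2,4,6-triisopropylphenyl)ethoxy]oxolan-2-one F5. E1cB elimination of F5 (LiHMDS, THF, −78 → 0 °C) then gives 24, where the fallback comes back to the route.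

**Further compounds**

F1 | step 3 | (2S,5R)-5-(2-bromoprop-2-en-1-yl)-2-tert-butyl-5-methyl-1,3-dioxolan-4-one | C=C(Br)C[C@@]1(C)O[C@H](C(C)(C)C)OC1=O
F2 | step 3 | (2S,5R)-5-(2-bromoprop-2-en-1-yl)-2-tert-butyl-5-methyl-1,3-dioxolan-4-ol (both anomers) | C=C(Br)C[C@@]1(C)O[C@H](C(C)(C)C)OC1O
F3 | step 3 | methyl (2Z,4R)-6-bromo-4-hydroxy-4-methylhepta-2,6-dienoate | C=C(Br)C[C@@](C)(O)/C=C\C(=O)OC
F4 | step 13 | (5R)-5-[(4S,8E)-2-[(acetoxymercurio)methyl]-2-hydroperoxy-4,8-dimethyl-10-phenyldec-8-en-1-yl]-5-methylfuran-2(5H)-one (both C6 epimers) | CC(=O)O[Hg]CC(OO)(C[C@@]1(C)OC(=O)C=C1)C[C@@H](C)CCC/C(C)=C/Cc1ccccc1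
F5 | step 12 | (4R,5R)-5-[(4S,8E)-4,8-dimethyl-2-methylidene-10-phenyldec-8-en-1-yl]-5-methyl-4-[(1R)-1-(2,4,6-triisopropylphenyl)ethoxy]oxolan-2-one | C=C(C[C@@]1(C)OC(=O)C[C@H]1O[C@H](C)c2c(C(C)C)cc(C(C)C)cc2C(C)C)C[C@@H](C)CCC/C(C)=C/Cc1ccccc1
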